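Start from the mirror.

all flasks: left-handed substrate 0.39 M; right-handed substrate 0.39 M
- larch: partner 0.80 equiv (in portions, 4); free catalyst 5 mol%; the very flask that is asked about, followed so far; portions every 4.0 min
- oak: partner 0.80 equiv (in portions, 4); free catalyst 3.4 mol%; run made earlier; portions every 4.0 min
- flask: partner 0.800 equiv (in portions, 4); free catalyst 5 mol%; the portions of partner follow each other after 4.0 min, the first at the start; time 12 h

| run | time / h | left-handed substrate / % | left-handed product / % |
|---|---|---|---|
| larch | 0.167 | 38.9 | 7.3 |
| larch | 0.500 | 27.5 | 11.1 |
| larch | 0.833 | 25.9 | 11.8 |
| larch | 1.33 | 26.5 | 11.9 |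
| larch | 2.00 | 26.0 | 12.5 |
| larch | 2.50 | 25.6 | 10.9 |
| oak | 0.417 | 32.8 | 10.5 |
| oak | 0.667 | 30.8 | 10.6 |
| oak | 1.00 | 30.1 | 8.8 |
| oak | 2.00 | 28.7 | 9.1 |
| oak | 3.00 | 28.4 | 8.8 |
| oak | 5.00 | 30.9 | 9.8 |

(readings scatter by 1 percentage point)

* the state of affairs at 12 h: stopped, and by what, or still going (forward and back rates have come level / the partner has run out first / it is still moving / all of the left-handed substrate has reacted / no working catalyst is left)
* part of the left-handed substrate and right-handed substrate together gone at 12 h
* the left-handed product standing at 12 h, as a percentage of the left-handed substrate and right-handed substrate together charged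

- free catalyst is single-handed; left-handed substrate and right-handed substrate are mirror images of each other, charged as a racemate, each of them at the stated concentration
- the reaction counts as stopped when no species that holds the left-handed substrate and right-handed substrate together changes by six tenths of a point or more over the second half of the time

Turn the time first: larch stands flat from 0.833 h and oak out to 5.00 h, so average the flat readings, which give in larch 11.8% of left-handed product for 24.0% of left-handed substrate lost, and in oak 9.12% for 20.5%.

Turn the catalyst next: suppose by hand that each catalyst holds one left-handed substrate, so that larch keeps 2.50% out of sight and oak 1.70%; that step of 0.8 percentage points is smaller than the 3.5 points between the two losses, so the loading moves the turnover as well. Turn the partner last: both runs got 0.80 equiv, yet larch lost 48.0% of its left-handed substrate and oak 41.0%.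

Now take the symmetric case as the zero of the scale: a product turning into its mirror image, of equal energy, ends in equal parts. Pooling both runs gives 0.519 for the mirror share, the left-handed product standing per left-handed substrate lost and not held, which is about half, while the same share, with the same 2.50% taken off as held, reads 0.849 in larch at 0.167 h. For the flask, which is larch carried on, I reckon 11.2% of left-handed product; the share tells what stands for a given turnover, not what ended it.

The forecast says no working catalyst is left, with 27% gone and 11.8% of left-handed product, above my figure, on the ground: "So the catalyst is dying".

The flask gives the partner has run out first, with 25.2% gone and 11.5% standing. Its partner, the limiting reagent, is at 0% against 50% of the left-handed substrate, while free catalyst stands at 13.3% of its charge; there the forecast parts from the flask.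

    2 partner → homo dimer (k = 0.490 M⁻¹ min⁻¹)
    partner + catalyst intermediate B → free catalyst + right-handed product (k = 1.80 M⁻¹ min⁻¹)
    free catalyst + right-handed substrate ⇌ catalyst intermediate B (K = 0.610 M⁻¹, k = 72.0 M⁻¹ min⁻¹)
    left-handed product ⇌ right-handed product (k = 0.0870 min⁻¹)
    partner + catalyst intermediate A → free catalyst + left-handed product (k = 5.60 M⁻¹ min⁻¹)
    free catalyst + left-handed substrate ⇌ catalyst intermediate A (K = 32.0 M⁻¹, k = 1200 M⁻¹ min⁻¹)

Note that the forward half-life of left-handed product, 0.13 h at 0.173 h, is short against the 12 h, and that left-handed and right-handed product end at 11.5% and 11.5%. Apply the share to the flask's 25.2%: it gives 11.8%. Apply it to the neighbour with 0.320 equiv of partner and 14.2% gone: it gives 6.07%, and that flask computes to 5.97%.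

Readings and results are calculated from invented constants; the scatter is artificial.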